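The cyclopenta[c]pyran (C1, O2, C3, C4, C4a, C5, C6, C7, C7a) is cut at the ring-fusion bond C4a–C7a. An acyclic C20 2,6-dienedial that already carries the (S)-acetate, both side-chain alkenes and the C7 formyl group masked as a diethyl acetal is cyclised by a secondary amine. The dienamine of the unbranched C1 enal attacks C4a of the branched C3 enal through C7a, which closes the five-membered ring (C4a, C5, C6, C7, C7a) and leaves the C1 and C3 aldehydes 1,5-related. Acid then closes the pyran through O2 and DDQ aromatises. The dial comes from an (S)-γ-lactone phosphonate (geranial plus allyl) and a C6 aldehyde.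

Key step: step 13

Assumption: geranial is used as the commercial E isomer (otherwise one extra MnO2 oxidation of geraniol supplies it); ring atoms carry cyclopenta[c]pyran numbers and side-chain atoms C1' to C8' throughout.

Step 1
Reactants: 1 geranial; 2 (−)-B-allyldiisopinocampheylborane [(−)-Ipc2B(allyl), from (+)-α-pinene]
Product: 4 (4S,5E)-6,10-dimethylundeca-1,5,9-trien-4-ol, via borinate 3 (not isolated)
Conditions: 2 (1 M in pentane), Et2O, −78 °C; then NaOH, H2O2, 0 °C → rt
Reagents that add atoms: (−)-B-allyldiisopinocampheylborane (2), C=CCB([C@@H]1C[C@@H]2C[C@@H](C2(C)C)[C@H]1C)[C@@H]1C[C@@H]2C[C@@H](C2(C)C)[C@H]1C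
Why: Brown allylboration through a chair Zimmerman–Traxler transition state, in which the (+)-α-pinene-derived reagent delivers allyl to the Si face of the enal carbonyl and so sets C2' as S, 1,2-addition being the only path open to an allylborane.

Step 2
Reactants: 4 (4S,5E)-6,10-dimethylundeca-1,5,9-trien-4-ol
Product: 6 (4S,5E)-6,10-dimethylundeca-5,9-diene-1,4-diol, via alkylborane 5 (not isolated)
Conditions: 9-BBN (2.2 equiv), THF, 0 °C → rt; then NaOH, H2O2, 0 °C
Reagents that add atoms: hydrogen peroxide, OO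
Why: Hydroboration–oxidation, in which 9-BBN adds anti-Markovnikov to the monosubstituted alkene far faster than to the two trisubstituted ones and alkaline H2O2 replaces boron by hydroxyl without touching C2'.

Step 3
Reactants: 6 (4S,5E)-6,10-dimethylundeca-5,9-diene-1,4-diol
Product: 8 (5S)-5-[(1E)-2,6-dimethylhepta-1,5-dien-1-yl]oxolan-2-one, via lactol 7 (not isolated)
Conditions: TEMPO (0.2 equiv), PhI(OAc)2 (2.5 equiv), CH2Cl2, rt
Reagents that add atoms: none
Why: TEMPO/PhI(OAc)2 oxidative lactonisation, in which the oxoammonium ion oxidises the primary alcohol first, the secondary hydroxyl traps the aldehyde as the five-membered lactol and this is oxidised on to the γ-lactone.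

Step 4
Reactants: 8 (5S)-5-[(1E)-2,6-dimethylhepta-1,5-dien-1-yl]oxolan-2-one
Product: 10 diethyl [(5S)-5-[(1E)-2,6-dimethylhepta-1,5-dien-1-yl]-2-oxooxolan-3-yl]phosphonate (both epimers at the phosphorus-bearing carbon), via enol phosphate 9 (not isolated)
Conditions: LiN(i-Pr)2 (1.1 equiv), THF, −78 °C; ClP(O)(OEt)2; then LiN(i-Pr)2 (2.2 equiv), −78 °C → rt; aq. NH4Cl
Reagents that add atoms: diethyl chlorophosphate, CCOP(=O)(Cl)OCC
Why: Vinyl phosphate to phosphonate rearrangement, in which O-phosphorylation of the lactone enolate is followed by a base-induced 1,3-shift of phosphorus from oxygen to carbon that is driven by formation of the stabilised phosphonate anion; C2' is not involved and the new centre at C4 is erased in step 8.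

Step 5
Reactants: 11 3,3-diethoxyprop-1-yne; 12 ethyl chloroformate
Product: 13 ethyl 4,4-diethoxybut-2-ynoate
Conditions: n-BuLi, THF, −78 °C; then 12, −78 → 0 °C
Reagents that add atoms: ethyl chloroformate (12), CCOC(=O)Cl
Why: Acylation of a lithium acetylide with a chloroformate, the acetal being inert to n-BuLi at low temperature.

Step 6
Reactants: 13 ethyl 4,4-diethoxybut-2-ynoate; 14 but-3-enylmagnesium bromide
Product: 15 ethyl (2Z)-3-(diethoxymethyl)hepta-2,6-dienoate
Conditions: 14 (1.2 equiv), CuBr·SMe2 (1.2 equiv), THF, −40 °C; then 13, −78 °C; MeOH then aq. NH4Cl at −78 °C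
Reagents that add atoms: but-3-enylmagnesium bromide (14), C=CCC[Mg]Br
Why: Syn carbocupration (conjugate addition) of the organocopper reagent to the ynoate puts the butenyl group on the β-carbon (C7), and protonation of the alkenylcopper at −78 °C keeps CO2Et and CH(OEt)2 cis; any erosion of this geometry is harmless because step 13 erases it.

Step 7
Reactants: 15 ethyl (2Z)-3-(diethoxymethyl)hepta-2,6-dienoate
Product: 17 ethyl (2Z)-3-(diethoxymethyl)-6-oxohex-2-enoate, via diol 16 (not isolated)
Conditions: OsO4 (2 mol%), NaIO4 (4 equiv), 2,6-lutidine, 1,4-dioxane/H2O, rt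
Reagents that add atoms: OsO4, O=[Os](=O)(=O)=O (oxygen carrier); NaIO4, [Na+].[O-]I(=O)(=O)=O (terminal oxidant)
Why: Lemieux–Johnson cleavage, in which OsO4 dihydroxylates the monosubstituted alkene in preference to the electron-poor trisubstituted enoate, NaIO4 cleaves the diol and 2,6-lutidine keeps the acetal intact.

Step 8
Reactants: 10 diethyl [(5S)-5-[(1E)-2,6-dimethylhepta-1,5-dien-1-yl]-2-oxooxolan-3-yl]phosphonate; 17 ethyl (2Z)-3-(diethoxymethyl)-6-oxohex-2-enoate
Product: 18 ethyl (2Z,6E)-3-(diethoxymethyl)-6-[(5S)-5-[(1E)-2,6-dimethylhepta-1,5-dien-1-yl]-2-oxooxolan-3-ylidene]hex-2-enoate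
Conditions: NaH, THF, 0 °C; then 17, 0 °C → rt
Reagents that add atoms: none
Why: Horner–Wadsworth–Emmons olefination of an α-phosphono lactone with an aliphatic aldehyde forms C4=C4a and should favour the E alkylidene lactone (chain trans to the carbonyl), while the β,β-disubstituted enoate is too hindered to act as a Michael acceptor.

Step 9
Reactants: 18 ethyl (2Z,6E)-3-(diethoxymethyl)-6-[(5S)-5-[(1E)-2,6-dimethylhepta-1,5-dien-1-yl]-2-oxooxolan-3-ylidene]hex-2-enoate
Product: 19 (2Z,6E,9S,10E)-3-(diethoxymethyl)-7-(hydroxymethyl)-11,15-dimethylhexadeca-2,6,10,14-tetraene-1,9-diol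
Conditions: i-Bu2AlH (6 equiv), CH2Cl2, −78 → 0 °C; aq. KNaC4H4O6
Reagents that add atoms: none
Why: i-Bu2AlH reduces the lactone and the conjugated ester in the 1,2-sense to allylic alcohols and leaves the acetal, the alkene geometries and C2' unchanged.

Step 10
Reactants: 19 (2Z,6E,9S,10E)-3-(diethoxymethyl)-7-(hydroxymethyl)-11,15-dimethylhexadeca-2,6,10,14-tetraene-1,9-diol
Product: 21 (2Z,6E,9S,10E)-1-[(tert-butyldimethylsilyl)oxy]-7-{[(tert-butyldimethylsilyl)oxy]methyl}-3-(diethoxymethyl)-11,15-dimethylhexadeca-2,6,10,14-tetraen-9-yl acetate, via bis-silyl ether 20 (not isolated)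
Conditions: TBSCl (2.1 equiv), imidazole, CH2Cl2, −10 °C; then Ac2O, DMAP, pyridine, rt
Reagents that add atoms: tert-butyldimethylsilyl chloride, CC(C)(C)[Si](C)(C)Cl; acetic anhydride, CC(=O)OC(C)=O
Why: Steric differentiation, in which TBSCl/imidazole silylates the two primary allylic hydroxyls much faster than the secondary one, which is then acetylated by DMAP-catalysed acylation with retention at C2'.

Step 11
Reactants: 21 (2Z,6E,9S,10E)-1-[(tert-butyldimethylsilyl)oxy]-7-{[(tert-butyldimethylsilyl)oxy]methyl}-3-(diethoxymethyl)-11,15-dimethylhexadeca-2,6,10,14-tetraen-9-yl acetate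
Product: 22 (2Z,6E,9S,10E)-3-(diethoxymethyl)-1-hydroxy-7-(hydroxymethyl)-11,15-dimethylhexadeca-2,6,10,14-tetraen-9-yl acetate
Conditions: Bu4NF (2.5 equiv), AcOH (2.5 equiv), THF, 0 °C → rt
Reagents that add atoms: none
Why: Fluoride cleavage of the primary silyl ethers, with acetic acid buffering so that the acetate neither migrates nor is cleaved and the acetal is not exchanged by the neighbouring cis hydroxyl.

Step 12
Reactants: 22 (2Z,6E,9S,10E)-3-(diethoxymethyl)-1-hydroxy-7-(hydroxymethyl)-11,15-dimethylhexadeca-2,6,10,14-tetraen-9-yl acetate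
Product: 23 (2Z,6E,9S,10E)-3-(diethoxymethyl)-7-formyl-11,15-dimethyl-1-oxohexadeca-2,6,10,14-tetraen-9-yl acetate
Conditions: MnO2 (30 equiv), CH2Cl2, rt
Reagents that add atoms: none
Why: MnO2 oxidises both primary allylic alcohols to the enals and stops there, the allylic acetate, the acetal and the isolated alkenes being inert.

Step 13
Reactants: 23 (2Z,6E,9S,10E)-3-(diethoxymethyl)-7-formyl-11,15-dimethyl-1-oxohexadeca-2,6,10,14-tetraen-9-yl acetate
Product: 25 (4S,5E)-2-[3-(diethoxymethyl)-2-formylcyclopent-2-en-1-yl]-6,10-dimethyl-1-oxoundeca-5,9-dien-4-yl acetate (mixture at C4 and C4a), via dienamine 24 (not isolated)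
Conditions: (S)-2-[diphenyl(trimethylsilyloxy)methyl]pyrrolidine (20 mol%), PhCO2H (20 mol%), CH2Cl2, rt
Reagents that add atoms: none
Why: The bulky amine condenses with the α-unbranched C1 enal, γ-deprotonation at C6 gives dienamine 24, its α-carbon C7a adds to C4a of the C3 enal, and proton transfer followed by hydrolysis returns the conjugated C7=C7a enal and the catalyst. The closest known reaction type is the amine-catalysed dienamine Rauhut–Currier cyclisation of 2,6-dienedials to cyclopentene carbaldehydes. The ring (C4a, C5, C6, C7, C7a) closes in a 5-exo-trig Michael addition with the enamine double bond exocyclic to the forming ring. C4a and C4 become stereocentres without useful control and are carried as a mixture because both turn sp2 in steps 14 and 15, while C2' is remote and untouched, so either enantiomer of the catalyst serves. The step needs condensation at C1 instead of C3, which the α-branch at C4 secures through allylic strain in its iminium ion, and α- instead of γ-attack, which ring size secures since C6 could only close a three-membered ring. The acetal on C7 sits at a non-nucleophilic position of the dienamine and is stable to benzoic acid.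

Step 14
Reactants: 25 (4S,5E)-2-[3-(diethoxymethyl)-2-formylcyclopent-2-en-1-yl]-6,10-dimethyl-1-oxoundeca-5,9-dien-4-yl acetate
Product: 28 (2S,3E)-1-(7-formyl-4a,5-dihydrocyclopenta[c]pyran-4-yl)-4,8-dimethylnona-3,7-dien-2-yl acetate (used crude), via lactol acetal 26 (not isolated), via dienol ether acetal 27 (not isolated)
Conditions: PPTS (0.2 equiv), benzene, 50 °C; then acetone/H2O (20:1), rt
Reagents that add atoms: water, O
Why: Acid-catalysed enol-lactol formation and dehydration as in iridoid dialdehydes, in which the C3 carbonyl oxygen (O2) adds to the protonated C1 enal and H4 is lost to give 26, the allylic oxocarbenium ion at C1 loses H6 to give 27 and the now electron-rich vinylic acetal is hydrolysed in wet acetone; PPTS is too weak to ionise the allylic acetate, and any double-bond isomer at this oxidation level would converge in step 15.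

Step 15
Reactants: 28 (2S,3E)-1-(7-formyl-4a,5-dihydrocyclopenta[c]pyran-4-yl)-4,8-dimethylnona-3,7-dien-2-yl acetate
Product: 29 (2S,3E)-1-(7-formylcyclopenta[c]pyran-4-yl)-4,8-dimethylnona-3,7-dien-2-yl acetate (CNP0325919.1)
Conditions: DDQ (1.1 equiv), 1,4-dioxane, rt
Reagents that add atoms: none
Why: DDQ dehydrogenation, in which hydride abstraction from the doubly allylic C4a–H of the 4H-pyran gives a pyrylium-type cation that loses H5 to the 10π cyclopenta[c]pyran stabilised by the C7 formyl group, while the isolated trisubstituted alkenes and the acetate should not react at room temperature.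

Compound list
1 | geranial, (2E)-3,7-dimethylocta-2,6-dienal | CC(C)=CCC/C(C)=C/C=O | starting material
2 | (−)-B-allyldiisopinocampheylborane | C=CCB([C@@H]1C[C@@H]2C[C@@H](C2(C)C)[C@H]1C)[C@@H]1C[C@@H]2C[C@@H](C2(C)C)[C@H]1C | starting material
3 | diisopinocampheylborinate of 4 | C=CC[C@H](OB([C@@H]1C[C@@H]2C[C@@H](C2(C)C)[C@H]1C)[C@@H]1C[C@@H]2C[C@@H](C2(C)C)[C@H]1C)/C=C(\C)CCC=C(C)C | intermediate (not isolated)
4 | (4S,5E)-6,10-dimethylundeca-1,5,9-trien-4-ol | C=CC[C@H](O)/C=C(\C)CCC=C(C)C | intermediate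
5 | B-[(4S,5E)-4-hydroxy-6,10-dimethylundeca-5,9-dien-1-yl]-9-borabicyclo[3.3.1]nonane (hydroxyl written free) | C(CC[C@H](O)/C=C(\C)CCC=C(C)C)B1C2CCCC1CCC2 | intermediate (not isolated)
6 | (4S,5E)-6,10-dimethylundeca-5,9-diene-1,4-diol | OCCC[C@H](O)/C=C(\C)CCC=C(C)C | intermediate
7 | (5S)-5-[(1E)-2,6-dimethylhepta-1,5-dien-1-yl]oxolan-2-ol | OC1CC[C@@H](/C=C(\C)CCC=C(C)C)O1 | intermediate (not isolated)
8 | (5S)-5-[(1E)-2,6-dimethylhepta-1,5-dien-1-yl]oxolan-2-one | O=C1CC[C@@H](/C=C(\C)CCC=C(C)C)O1 | intermediate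
9 | diethyl (5S)-5-[(1E)-2,6-dimethylhepta-1,5-dien-1-yl]-4,5-dihydrofuran-2-yl phosphate | CCOP(=O)(OCC)OC1=CC[C@@H](/C=C(\C)CCC=C(C)C)O1 | intermediate (not isolated)
10 | diethyl [(5S)-5-[(1E)-2,6-dimethylhepta-1,5-dien-1-yl]-2-oxooxolan-3-yl]phosphonate | CCOP(=O)(OCC)C1C[C@@H](/C=C(\C)CCC=C(C)C)OC1=O | intermediate
11 | 3,3-diethoxyprop-1-yne | C#CC(OCC)OCC | starting material
12 | ethyl chloroformate | CCOC(=O)Cl | starting material
13 | ethyl 4,4-diethoxybut-2-ynoate | CCOC(=O)C#CC(OCC)OCC | intermediate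
14 | but-3-enylmagnesium bromide | C=CCC[Mg]Br | starting material
15 | ethyl (2Z)-3-(diethoxymethyl)hepta-2,6-dienoate | CCOC(=O)/C=C(\C(OCC)OCC)CCC=C | intermediate
16 | ethyl (2Z)-3-(diethoxymethyl)-6,7-dihydroxyhept-2-enoate | CCOC(=O)/C=C(\C(OCC)OCC)CCC(O)CO | intermediate (not isolated)
17 | ethyl (2Z)-3-(diethoxymethyl)-6-oxohex-2-enoate | CCOC(=O)/C=C(\C(OCC)OCC)CCC=O | intermediate
18 | ethyl (2Z,6E)-3-(diethoxymethyl)-6-[(5S)-5-[(1E)-2,6-dimethylhepta-1,5-dien-1-yl]-2-oxooxolan-3-ylidene]hex-2-enoate | CCOC(=O)/C=C(\C(OCC)OCC)CC/C=C1\C[C@@H](/C=C(\C)CCC=C(C)C)OC1=O | intermediate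
19 | (2Z,6E,9S,10E)-3-(diethoxymethyl)-7-(hydroxymethyl)-11,15-dimethylhexadeca-2,6,10,14-tetraene-1,9-diol | OC/C=C(\C(OCC)OCC)CC/C=C(/CO)C[C@H](O)/C=C(\C)CCC=C(C)C | intermediate
20 | 1,7-(hydroxymethyl) bis-TBS ether of 19 with the C9 hydroxyl free | CC(C)(C)[Si](C)(C)OC/C=C(\C(OCC)OCC)CC/C=C(/CO[Si](C)(C)C(C)(C)C)C[C@H](O)/C=C(\C)CCC=C(C)C | intermediate (not isolated)
21 | (2Z,6E,9S,10E)-1-[(tert-butyldimethylsilyl)oxy]-7-{[(tert-butyldimethylsilyl)oxy]methyl}-3-(diethoxymethyl)-11,15-dimethylhexadeca-2,6,10,14-tetraen-9-yl acetate | CC(C)(C)[Si](C)(C)OC/C=C(\C(OCC)OCC)CC/C=C(/CO[Si](C)(C)C(C)(C)C)C[C@H](OC(C)=O)/C=C(\C)CCC=C(C)C | intermediate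
22 | (2Z,6E,9S,10E)-3-(diethoxymethyl)-1-hydroxy-7-(hydroxymethyl)-11,15-dimethylhexadeca-2,6,10,14-tetraen-9-yl acetate | OC/C=C(\C(OCC)OCC)CC/C=C(/CO)C[C@H](OC(C)=O)/C=C(\C)CCC=C(C)C | intermediate
23 | (2Z,6E,9S,10E)-3-(diethoxymethyl)-7-formyl-11,15-dimethyl-1-oxohexadeca-2,6,10,14-tetraen-9-yl acetate (key-step precursor) | O=C/C=C(\C(OCC)OCC)CC/C=C(/C=O)C[C@H](OC(C)=O)/C=C(\C)CCC=C(C)C | intermediate
24 | C1 dienamine of 23 with (S)-2-[diphenyl(trimethylsilyloxy)methyl]pyrrolidine | C[Si](C)(C)OC(c1ccccc1)(c1ccccc1)[C@@H]1CCCN1/C=C/C(C(OCC)OCC)=C\C/C=C(/C=O)C[C@H](OC(C)=O)/C=C(\C)CCC=C(C)C | intermediate (not isolated)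
25 | (4S,5E)-2-[3-(diethoxymethyl)-2-formylcyclopent-2-en-1-yl]-6,10-dimethyl-1-oxoundeca-5,9-dien-4-yl acetate (key-step product) | O=CC1=C(C(OCC)OCC)CCC1C(C=O)C[C@H](OC(C)=O)/C=C(\C)CCC=C(C)C | intermediate
26 | (2S,3E)-1-[7-(diethoxymethyl)-1-hydroxy-1,4a,5,6-tetrahydrocyclopenta[c]pyran-4-yl]-4,8-dimethylnona-3,7-dien-2-yl acetate | OC1OC=C(C[C@H](OC(C)=O)/C=C(\C)CCC=C(C)C)C2CCC(C(OCC)OCC)=C12 | intermediate (not isolated)
27 | (2S,3E)-1-[7-(diethoxymethyl)-4a,5-dihydrocyclopenta[c]pyran-4-yl]-4,8-dimethylnona-3,7-dien-2-yl acetate | CC(=O)O[C@H](/C=C(\C)CCC=C(C)C)CC1=COC=C2C(C(OCC)OCC)=CCC12 | intermediate (not isolated)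
28 | (2S,3E)-1-(7-formyl-4a,5-dihydrocyclopenta[c]pyran-4-yl)-4,8-dimethylnona-3,7-dien-2-yl acetate | CC(=O)O[C@H](/C=C(\C)CCC=C(C)C)CC1=COC=C2C(C=O)=CCC12 | intermediate
29 | (2S,3E)-1-(7-formylcyclopenta[c]pyran-4-yl)-4,8-dimethylnona-3,7-dien-2-yl acetate | CC(=O)O[C@H](/C=C(\C)CCC=C(C)C)Cc1cocc2c(C=O)ccc1-2 | target

Total step count: 15. Longest linear sequence: 12 steps (steps 1–4, then 8–15); steps 5–7 form the second branch.

Steps most likely to fail

Step 13. The amine may condense at the C3 enal as well, the dienamine may oligomerise intermolecularly instead of closing the ring, or dienamine formation next to the bulky acetal may be slow. The fallback sets out from 23 and replaces dienamine generation by hydride-triggered enamine generation. An organocatalytic reductive Michael cyclisation (Hantzsch ester, an imidazolidinone hydrochloride catalyst, dioxane) delivers hydride to C7 of the C1 iminium ion, the only enal that forms an iminium ion readily. The resulting enamine adds through C7a to C4a and should give (4S,5E)-2-[3-(diethoxymethyl)-2-formylcyclopentyl]-6,10-dimethyl-1-oxoundeca-5,9-dien-4-yl acetate F1. PPTS in benzene followed by wet acetone, as in step 14, should then give (2S,3E)-1-(7-formyl-4a,5,6,7-tetrahydrocyclopenta[c]pyran-4-yl)-4,8-dimethylnona-3,7-dien-2-yl acetate F2. DDQ (2.2 equiv) removes four hydrogens and the route is rejoined at 29.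

Step 14. Ring closure through O2 may stay incomplete, the acid-labile dienol ether may hydrate or oligomerise, or the unmasked formyl group may enter aldol chemistry. The fallback sets out from 25 and separates unmasking from dehydration. Amberlyst-15 in wet acetone hydrolyses the acetal, and the trialdehyde should settle as its ring tautomer (2S,3E)-1-(7-formyl-1-hydroxy-1,4a,5,6-tetrahydrocyclopenta[c]pyran-4-yl)-4,8-dimethylnona-3,7-dien-2-yl acetate F3. The lactol hydroxyl is then activated and eliminated under basic conditions (MsCl, Et3N, CH2Cl2, −20 °C) instead of by acid catalysis, and the route is rejoined at 28.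

Step 10. Discrimination between the two primary and the secondary allylic hydroxyls may be poor (over- or under-silylation), and the silyl ethers may be hard to remove cleanly in step 11. The fallback sets out from 19 and uses no silyl groups. Exhaustive acetylation (Ac2O, pyridine, DMAP) gives (2Z,6E,9S,10E)-7-(acetoxymethyl)-3-(diethoxymethyl)-11,15-dimethylhexadeca-2,6,10,14-tetraene-1,9-diyl diacetate F4. Candida antarctica lipase B in pH 7 buffer/acetone then hydrolyses only the two unhindered primary acetates, and the route is rejoined at 22.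

Further compounds
F1 | step 13 | (4S,5E)-2-[3-(diethoxymethyl)-2-formylcyclopentyl]-6,10-dimethyl-1-oxoundeca-5,9-dien-4-yl acetate | O=CC1C(C(OCC)OCC)CCC1C(C=O)C[C@H](OC(C)=O)/C=C(\C)CCC=C(C)C
F2 | step 13 | (2S,3E)-1-(7-formyl-4a,5,6,7-tetrahydrocyclopenta[c]pyran-4-yl)-4,8-dimethylnona-3,7-dien-2-yl acetate | CC(=O)O[C@H](/C=C(\C)CCC=C(C)C)CC1=COC=C2C(C=O)CCC12
F3 | step 14 | (2S,3E)-1-(7-formyl-1-hydroxy-1,4a,5,6-tetrahydrocyclopenta[c]pyran-4-yl)-4,8-dimethylnona-3,7-dien-2-yl acetate | OC1OC=C(C[C@H](OC(C)=O)/C=C(\C)CCC=C(C)C)C2CCC(C=O)=C12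
F4 | step 10 | (2Z,6E,9S,10E)-7-(acetoxymethyl)-3-(diethoxymethyl)-11,15-dimethylhexadeca-2,6,10,14-tetraene-1,9-diyl diacetate | CC(=O)OC/C=C(\C(OCC)OCC)CC/C=C(/COC(C)=O)C[C@H](OC(C)=O)/C=C(\C)CCC=C(C)C
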